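**Retrosynthetic overview**
1. Sodwanone B (37) is opened at the C-1–CH2 bond of ring B by a Stork–Danheiser alkylative transposition: dienone 17 (rings A/B) plus the alkyllithium from iodide 32 (rings C/D); one acid treatment then removes all masking groups.
2. Ring B is not closed as a six-membered ring: its C-1(=O)–C-2(Me)=C-3(O)–C-4(O) array is the four-membered ring of squarate-derived cyclobutenone 13, which is enlarged by C-4a=C-8a of a ready-made ring A (4π opening, 6π closure). This is possible because C-3/C-4 are contiguous oxygen-bearing carbons next to a C-1 carbonyl equivalent, and C-8a is fully substituted, so the dienone cannot aromatise.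
3. Ring A comes from 2,2-dimethylcyclohexane-1,3-dione; a C-7 tert-butyl ester, set together with C-6 by dynamic kinetic resolution, is a traceless control element for C-8a, later masks the C-6 ketone as its enolate and is finally lost as CO2.
4. Rings D and C are formed together by an epoxide-opening cascade of the geraniol-derived diepoxy β-keto ester 23; C-6 and C-7 of ring C follow by equilibration and face-selective hydrogenation.
5. Ring order: A, then B (ring expansion); D and C (cascade); union; deprotection.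

Key step: step 9

Remark (locants): decalin half: ring B = C-1 (side-chain carbon), C-2 (Me), C-3 (C=O), C-4 (OH), C-4a, C-8a; ring A = C-4a, C-5 (CMe2), C-6 (C=O), C-7, C-8, C-8a. Other half: 1-benzoxepine numbering, O-1, C-2 (CMe2), C-3 (C=O), C-5a (quaternary), C-6 (side chain), C-7 (Me), C-9a.
Remark (assumptions): the sense of the (R)-BINAP reduction in step 5 is taken by analogy with 2-alkoxycarbonylcycloalkanones; the Shi ketone from D-fructose is taken to give the (6R)-epoxide in step 13, a centre that is erased in step 21.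

**Route**

Step 1
Reactants: 1 dimethyl squarate
Product: 3 3-methoxy-4-methylcyclobut-3-ene-1,2-dione, via hydroxy adduct 2 (not isolated)
Conditions: MeLi, THF, −78 °C; then (CF3CO)2O, −78 °C → rt
Reagents that add atoms: methyllithium (C[Li])
Why: 1,2-addition of MeLi to one squarate carbonyl, then trifluoroacetylation of the alkoxide, which collapses with loss of methyl trifluoroacetate to the cyclobutenedione (standard squarate mono-alkylation); no stereocentre remains.

Step 2
Reactants: 4 2,2-dimethylcyclohexane-1,3-dione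
Product: 5 2,2,4-trimethylcyclohexane-1,3-dione (racemic)
Conditions: LiN(iPr)2, THF, −78 °C; MeI, −78 → 0 °C
Reagents that add atoms: iodomethane (CI)
Why: kinetic lithium enolate alkylation at the only enolisable positions (C-2 is quaternary); the new centre is racemic and becomes trigonal in step 4.

Step 3
Reactants: 5 2,2,4-trimethylcyclohexane-1,3-dione
Product: 6 tert-butyl 3,3,5-trimethyl-2,4-dioxocyclohexane-1-carboxylate
Conditions: LiN(iPr)2 (2.2 equiv), THF, −78 °C; Boc2O, −78 → 0 °C; H2O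
Reagents that add atoms: di-tert-butyl dicarbonate (CC(C)(C)OC(=O)OC(=O)OC(C)(C)C)
Why: C-acylation of the kinetic enolate (deprotonation at the CH2 of C-6, not at CHMe) with Boc2O, the second equivalent of base holding the β-keto ester as its enolate; no controlled stereocentre.

Step 4
Reactants: 6 tert-butyl 3,3,5-trimethyl-2,4-dioxocyclohexane-1-carboxylate
Product: 7 tert-butyl 3,5,5-trimethyl-6-oxo-4-(trifluoromethylsulfonyloxy)cyclohex-3-ene-1-carboxylate
Conditions: NaH (1.0 equiv), THF, 0 °C; KN(SiMe3)2 (1.1 equiv), −78 °C; PhNTf2, −78 → 0 °C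
Reagents that add atoms: N-phenylbis(trifluoromethanesulfonimide) (O=S(=O)(N(c1ccccc1)S(=O)(=O)C(F)(F)F)C(F)(F)F)
Why: selective enol triflation of a dianion: the β-keto ester is parked as its sodium enolate, KN(SiMe3)2 removes the only remaining α-proton (CHMe next to the other ketone) and the more reactive ketone enolate oxygen is triflated; the CHMe centre disappears.

Step 5
Reactants: 7 tert-butyl 3,5,5-trimethyl-6-oxo-4-(trifluoromethylsulfonyloxy)cyclohex-3-ene-1-carboxylate
Product: 8 tert-butyl (1R,6S)-6-hydroxy-3,5,5-trimethyl-4-(trifluoromethylsulfonyloxy)cyclohex-3-ene-1-carboxylate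
Conditions: RuCl2[(R)-BINAP] (1 mol %), H2 (80 atm), CH2Cl2, 50 °C
Reagents that add atoms: none
Why: Noyori asymmetric hydrogenation of a β-keto ester with dynamic kinetic resolution: C-1 epimerises through the enol faster than reduction and the (R)-BINAP catalyst should reduce one enantiomer to the trans (1R,6S) hydroxy ester, setting both centres.

Step 6
Reactants: 8 tert-butyl (1R,6S)-6-hydroxy-3,5,5-trimethyl-4-(trifluoromethylsulfonyloxy)cyclohex-3-ene-1-carboxylate
Product: 9 tert-butyl (1R,6S)-3,5,5-trimethyl-6-(triethylsilyloxy)-4-(trifluoromethylsulfonyloxy)cyclohex-3-ene-1-carboxylate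
Conditions: Et3SiOTf, 2,6-lutidine, CH2Cl2, −78 → 0 °C
Reagents that add atoms: triethylsilyl trifluoromethanesulfonate (CC[Si](CC)(CC)OS(=O)(=O)C(F)(F)F)
Why: silylation of the hindered secondary alcohol with a silyl triflate; stereocentres untouched.

Step 7
Reactants: 9 tert-butyl (1R,6S)-3,5,5-trimethyl-6-(triethylsilyloxy)-4-(trifluoromethylsulfonyloxy)cyclohex-3-ene-1-carboxylate
Product: 10 tert-butyl (1R,6S)-3,5,5-trimethyl-6-(triethylsilyloxy)-4-(trimethylstannyl)cyclohex-3-ene-1-carboxylate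
Conditions: Me3SnSnMe3, Pd(PPh3)4 (5 mol %), LiCl, THF, reflux
Reagents that add atoms: hexamethyldistannane (C[Sn](C)(C)[Sn](C)(C)C)
Why: palladium-catalysed stannylation of an enol triflate (oxidative addition, transmetalation with the distannane, reductive elimination); no stereocentre involved.

Step 8
Reactants: 10 tert-butyl (1R,6S)-3,5,5-trimethyl-6-(triethylsilyloxy)-4-(trimethylstannyl)cyclohex-3-ene-1-carboxylate; 3 3-methoxy-4-methylcyclobut-3-ene-1,2-dione
Product: 13 4-[(4R,5S)-4-(tert-butoxycarbonyl)-2,6,6-trimethyl-5-(triethylsilyloxy)cyclohex-1-en-1-yl]-3-methoxy-4-(methoxymethoxy)-2-methylcyclobut-2-en-1-one (both C-4 epimers), via alkenyllithium 11 (not isolated), via lithium alkoxide 12 (not isolated)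
Conditions: MeLi (1.05 equiv), THF, −78 °C; 3, −78 °C; MeOCH2Cl, −78 → 0 °C
Reagents that add atoms: chloromethyl methyl ether (COCCl)
Why: tin–lithium exchange, 1,2-addition of the alkenyllithium to the C-2 carbonyl of 3 (the other carbonyl is a vinylogous ester) and O-alkylation of the tertiary alkoxide; the new C-4 centre forms unselectively and is erased in step 9.

Step 9
Reactants: 13 4-[(4R,5S)-4-(tert-butoxycarbonyl)-2,6,6-trimethyl-5-(triethylsilyloxy)cyclohex-1-en-1-yl]-3-methoxy-4-(methoxymethoxy)-2-methylcyclobut-2-en-1-one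
Product: 15 tert-butyl (6S,7R,8aS)-3-methoxy-4-(methoxymethoxy)-2,5,5,8a-tetramethyl-1-oxo-6-(triethylsilyloxy)-1,5,6,7,8,8a-hexahydronaphthalene-7-carboxylate, via dienylketene 14 (not isolated)
Conditions: toluene (0.01 M), 110 °C, argon
Reagents that add atoms: none
Why: Heating opens the cyclobutenone by conrotatory 4π cleavage of the C-1–C-4 bond, the C-4 methoxymethoxy donor turning outward and the cyclohexenyl group inward, to the (Z)-dienylketene 14, and a 6π electrocyclization then joins the ketene carbon (C-1) to the alkene terminus C-8a. The closest known reaction type is the thermal ring expansion of 4-alkenyl-4-alkoxycyclobutenones (Moore rearrangement), which stops here at the cyclohexa-2,4-dienone because C-8a carries no hydrogen. Ring B closes in the six-centre disrotatory 6π mode, the four ring atoms C-1 to C-4 being extended by C-4a and C-8a of ring A. The one new stereocentre, C-8a, is controlled by the C-7 tert-butyl ester: with the trans C-6 silyloxy group it holds ring A in the diequatorial half-chair (the diaxial form has a syn-axial ester/C-5 methyl contact), and only bond formation on the face cis to the ester leads directly to a chair with the 8a-methyl axial and the ester equatorial, whereas the other face needs the diaxial half-chair or a boat and ends with a 1,3-diaxial methyl/ester pair. The step needs this facial selectivity and the Z ketene geometry, the latter secured by outward rotation of the alkoxy group; the two C-4 epimers of 13 converge because C-4 becomes trigonal.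

Step 10
Reactants: 15 tert-butyl (6S,7R,8aS)-3-methoxy-4-(methoxymethoxy)-2,5,5,8a-tetramethyl-1-oxo-6-(triethylsilyloxy)-1,5,6,7,8,8a-hexahydronaphthalene-7-carboxylate
Product: 16 tert-butyl (6S,7R,8aS)-6-hydroxy-3-methoxy-4-(methoxymethoxy)-2,5,5,8a-tetramethyl-1-oxo-1,5,6,7,8,8a-hexahydronaphthalene-7-carboxylate
Conditions: HF·pyridine, pyridine, THF, 0 °C
Reagents that add atoms: none
Why: fluoride cleavage of the alkyl triethylsilyl ether; the enol acetal, the vinylogous ester and the tert-butyl ester should be inert to buffered HF·pyridine.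

Step 11
Reactants: 16 tert-butyl (6S,7R,8aS)-6-hydroxy-3-methoxy-4-(methoxymethoxy)-2,5,5,8a-tetramethyl-1-oxo-1,5,6,7,8,8a-hexahydronaphthalene-7-carboxylate
Product: 17 tert-butyl (8aS)-3-methoxy-4-(methoxymethoxy)-2,5,5,8a-tetramethyl-1,6-dioxo-1,5,6,7,8,8a-hexahydronaphthalene-7-carboxylate
Conditions: Dess–Martin periodinane, CH2Cl2, 0 °C → rt
Reagents that add atoms: none
Why: Dess–Martin oxidation of the secondary alcohol to the β-keto ester; C-7 has done its work and now equilibrates, C-8a is untouched.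

Step 12
Reactants: 18 geraniol
Product: 19 (2S,3S)-2,3-epoxygeraniol
Conditions: Ti(OiPr)4 (5 mol %), L-(+)-diethyl tartrate (6 mol %), t-BuOOH, 4 Å molecular sieves, CH2Cl2, −20 °C
Reagents that add atoms: tert-butyl hydroperoxide (CC(C)(C)OO)
Why: Sharpless asymmetric epoxidation of the allylic alcohol, L-(+)-tartrate giving the (2S,3S)-epoxide; the remote alkene is untouched.

Step 13
Reactants: 19 (2S,3S)-2,3-epoxygeraniol
Product: 20 (2S,3S,6R)-2,3:6,7-diepoxy-3,7-dimethyloctan-1-ol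
Conditions: Shi ketone from D-fructose (30 mol %), KHSO5, aq. K2CO3 buffer (pH 10.5), Bu4NHSO4, MeCN/dimethoxymethane, 0 °C
Reagents that add atoms: potassium peroxymonosulfate ([K+].[O-]S(=O)(=O)OO)
Why: Shi epoxidation (chiral dioxirane) of the remaining trisubstituted alkene; the catalyst sets C-6, a centre that is oxidised away in step 21.

Step 14
Reactants: 20 (2S,3S,6R)-2,3:6,7-diepoxy-3,7-dimethyloctan-1-ol
Product: 21 (2R,3S,6R)-2,3:6,7-diepoxy-1-iodo-3,7-dimethyloctane
Conditions: I2, PPh3, imidazole, Et2O/MeCN, 0 °C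
Reagents that add atoms: iodine (II)
Why: Appel-type iodination of the primary alcohol (alkoxyphosphonium displaced by iodide); epoxides and stereocentres are untouched (the C-2 descriptor changes only by priority).

Step 15
Reactants: 22 methyl acetoacetate; 21 (2R,3S,6R)-2,3:6,7-diepoxy-1-iodo-3,7-dimethyloctane
Product: 23 methyl (6S,7S,10R)-6,7:10,11-diepoxy-7,11-dimethyl-3-oxododecanoate
Conditions: NaH, THF, 0 °C; n-BuLi, −10 °C; 21, −10 → 0 °C; H2O
Reagents that add atoms: none
Why: γ-alkylation of the acetoacetate dianion (the terminal, more basic carbanion reacts) by SN2 at the primary iodide; stereocentres untouched.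

Step 16
Reactants: 23 methyl (6S,7S,10R)-6,7:10,11-diepoxy-7,11-dimethyl-3-oxododecanoate
Product: 24 methyl (3R,5aS,9aS)-3-hydroxy-2,2,5a-trimethyl-7-oxodecahydro-1-benzoxepine-6-carboxylate
Conditions: BF3·OEt2 (0.5 equiv), CH2Cl2, −78 → −20 °C
Reagents that add atoms: none
Why: Lewis acid epoxide-opening cascade that merges an endo-selective polyepoxide oxacyclization with an epoxy β-keto ester carbocyclization: the C-6/C-7 epoxide oxygen opens the terminal epoxide at tertiary C-11 (7-endo) and the enol carbon C-2 opens C-7 with inversion, so that retention at C-6 and inversion at C-7 fix the trans ring fusion (C-9a, C-5a) from the Sharpless epoxide.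

Step 17
Reactants: 24 methyl (3R,5aS,9aS)-3-hydroxy-2,2,5a-trimethyl-7-oxodecahydro-1-benzoxepine-6-carboxylate
Product: 25 methyl (3R,5aS,9aS)-3-hydroxy-6-(2-methoxy-2-oxoethyl)-2,2,5a-trimethyl-7-oxodecahydro-1-benzoxepine-6-carboxylate
Conditions: K2CO3, BrCH2CO2Me, acetone, 50 °C
Reagents that add atoms: methyl bromoacetate (COC(=O)CBr)
Why: C-alkylation of the β-keto ester potassium enolate with a reactive α-bromo ester; the new quaternary centre is not controlled and is destroyed in step 18, and the secondary alcohol is not deprotonated.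

Step 18
Reactants: 25 methyl (3R,5aS,9aS)-3-hydroxy-6-(2-methoxy-2-oxoethyl)-2,2,5a-trimethyl-7-oxodecahydro-1-benzoxepine-6-carboxylate
Product: 26 methyl 2-[(3R,5aS,6S,9aS)-3-hydroxy-2,2,5a-trimethyl-7-oxodecahydro-1-benzoxepin-6-yl]acetate
Conditions: LiCl, H2O, DMSO, 140 °C
Reagents that add atoms: none
Why: Krapcho dealkoxycarbonylation of the activated β-keto ester (chloride attacks the ester methyl, CO2 is lost); C-6 then equilibrates through the enol to the equatorial side chain, cis to the 5a-methyl group (thermodynamic control).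

Step 19
Reactants: 26 methyl 2-[(3R,5aS,6S,9aS)-3-hydroxy-2,2,5a-trimethyl-7-oxodecahydro-1-benzoxepin-6-yl]acetate
Product: 27 methyl 2-[(3R,5aS,9aS)-3-hydroxy-2,2,5a-trimethyl-7-methylidenedecahydro-1-benzoxepin-6-yl]acetate (C-6 as in 26)
Conditions: Ph3PCH3Br, KOtBu, toluene/THF, 0 → 60 °C
Reagents that add atoms: methyltriphenylphosphonium bromide (C[P+](c1ccccc1)(c1ccccc1)c1ccccc1.[Br-])
Why: Wittig methylenation of the ketone with excess ylide; C-6 stays in its equatorial, thermodynamic configuration.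

Step 20
Reactants: 27 methyl 2-[(3R,5aS,9aS)-3-hydroxy-2,2,5a-trimethyl-7-methylidenedecahydro-1-benzoxepin-6-yl]acetate
Product: 28 methyl 2-[(3R,5aS,6R,7R,9aS)-3-hydroxy-2,2,5a,7-tetramethyldecahydro-1-benzoxepin-6-yl]acetate
Conditions: H2 (1 atm), PtO2 (5 mol %), EtOAc, rt
Reagents that add atoms: none
Why: heterogeneous hydrogenation of the exocyclic methylene from the face opposite the axial 5a-methyl group, which should place the new C-7 methyl axial and cis to the 5a-methyl (any endocyclic isomer formed on the catalyst is reduced from the same face).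

Step 21
Reactants: 28 methyl 2-[(3R,5aS,6R,7R,9aS)-3-hydroxy-2,2,5a,7-tetramethyldecahydro-1-benzoxepin-6-yl]acetate
Product: 29 methyl 2-[(5aS,6R,7R,9aS)-2,2,5a,7-tetramethyl-3-oxodecahydro-1-benzoxepin-6-yl]acetate
Conditions: Dess–Martin periodinane, CH2Cl2, rt
Reagents that add atoms: none
Why: Dess–Martin oxidation of the oxepanol to the oxepan-3-one; the C-3 stereocentre is removed.

Step 22
Reactants: 29 methyl 2-[(5aS,6R,7R,9aS)-2,2,5a,7-tetramethyl-3-oxodecahydro-1-benzoxepin-6-yl]acetate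
Product: 30 methyl 2-[(5aS,6R,7R,9aS)-3,3-(ethylenedioxy)-2,2,5a,7-tetramethyldecahydro-1-benzoxepin-6-yl]acetate
Conditions: Me3SiOCH2CH2OSiMe3, Me3SiOTf (5 mol %), CH2Cl2, −78 → −20 °C
Reagents that add atoms: 1,2-bis(trimethylsilyloxy)ethane (C[Si](C)(C)OCCO[Si](C)(C)C)
Why: Noyori ketalization, driven by formation of hexamethyldisiloxane and suited to a hindered ketone; no stereocentre affected.

Step 23
Reactants: 30 methyl 2-[(5aS,6R,7R,9aS)-3,3-(ethylenedioxy)-2,2,5a,7-tetramethyldecahydro-1-benzoxepin-6-yl]acetate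
Product: 31 2-[(5aS,6R,7R,9aS)-3,3-(ethylenedioxy)-2,2,5a,7-tetramethyldecahydro-1-benzoxepin-6-yl]ethanol
Conditions: LiAlH4, THF, 0 °C; aqueous work-up
Reagents that add atoms: none
Why: hydride reduction of the methyl ester to the primary alcohol; the dioxolane is stable.

Step 24
Reactants: 31 2-[(5aS,6R,7R,9aS)-3,3-(ethylenedioxy)-2,2,5a,7-tetramethyldecahydro-1-benzoxepin-6-yl]ethanol
Product: 32 (5aS,6R,7R,9aS)-3,3-(ethylenedioxy)-6-(2-iodoethyl)-2,2,5a,7-tetramethyldecahydro-1-benzoxepine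
Conditions: I2, PPh3, imidazole, CH2Cl2, 0 °C → rt
Reagents that add atoms: iodine (II)
Why: Appel-type iodination of the primary alcohol; stereocentres untouched.

Step 25
Reactants: 32 (5aS,6R,7R,9aS)-3,3-(ethylenedioxy)-6-(2-iodoethyl)-2,2,5a,7-tetramethyldecahydro-1-benzoxepine; 17 tert-butyl (8aS)-3-methoxy-4-(methoxymethoxy)-2,5,5,8a-tetramethyl-1,6-dioxo-1,5,6,7,8,8a-hexahydronaphthalene-7-carboxylate
Product: 36 tert-butyl (8aR)-1-{2-[(5aS,6R,7R,9aS)-3,3-(ethylenedioxy)-2,2,5a,7-tetramethyldecahydro-1-benzoxepin-6-yl]ethyl}-4-(methoxymethoxy)-2,5,5,8a-tetramethyl-3,6-dioxo-3,5,6,7,8,8a-hexahydronaphthalene-7-carboxylate, via alkyllithium 33 (not isolated), via sodium enolate 34 (not isolated), via carbinol 35 (not isolated)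
Conditions: 32: t-BuLi (2.1 equiv), Et2O/pentane, −78 °C; 17: NaH (1.05 equiv), THF, 0 °C; combine at −78 → −30 °C; then 0.5 M aq. oxalic acid, THF, 0 °C → rt
Reagents that add atoms: water (O)
Why: Stork–Danheiser alkylative transposition: the primary alkyllithium adds 1,2 to the only free carbonyl (C-1 has no α-hydrogen; the C-6 ketone is masked as the sodium enolate of its β-keto ester), and mild acid ionises the doubly allylic carbinol and hydrolyses the C-3 enol ether to the C-3 ketone with C-1=C-2 in place; the carbinol centre does not persist.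

Step 26
Reactants: 36 tert-butyl (8aR)-1-{2-[(5aS,6R,7R,9aS)-3,3-(ethylenedioxy)-2,2,5a,7-tetramethyldecahydro-1-benzoxepin-6-yl]ethyl}-4-(methoxymethoxy)-2,5,5,8a-tetramethyl-3,6-dioxo-3,5,6,7,8,8a-hexahydronaphthalene-7-carboxylate
Product: 37 sodwanone B
Conditions: CF3CO2H/H2O/CH2Cl2 (10:1:10), 0 °C → 40 °C
Reagents that add atoms: water (O)
Why: acidolysis of the tert-butyl ester gives the β-keto acid, which decarboxylates, while the methoxymethyl enol ether and the dioxolane are hydrolysed to the diosphenol and the oxepanone; C-7 becomes CH2 and no stereocentre is touched.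

**Compound list**
1 | dimethyl squarate (3,4-dimethoxycyclobut-3-ene-1,2-dione) | COC1=C(OC)C(=O)C1=O | starting material
2 | 4-hydroxy-2,3-dimethoxy-4-methylcyclobut-2-en-1-one (as lithium alkoxide, racemic) | COC1=C(OC)C(C)(O)C1=O | intermediate
3 | 3-methoxy-4-methylcyclobut-3-ene-1,2-dione | COC1=C(C)C(=O)C1=O | intermediate
4 | 2,2-dimethylcyclohexane-1,3-dione | CC1(C)C(=O)CCCC1=O | starting material
5 | 2,2,4-trimethylcyclohexane-1,3-dione (racemic) | CC1CCC(=O)C(C)(C)C1=O | intermediate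
6 | tert-butyl 3,3,5-trimethyl-2,4-dioxocyclohexane-1-carboxylate (epimers and enol) | CC1CC(C(=O)OC(C)(C)C)C(=O)C(C)(C)C1=O | intermediate
7 | tert-butyl 3,5,5-trimethyl-6-oxo-4-(trifluoromethylsulfonyloxy)cyclohex-3-ene-1-carboxylate (racemic, keto/enol) | CC1=C(OS(=O)(=O)C(F)(F)F)C(C)(C)C(=O)C(C(=O)OC(C)(C)C)C1 | intermediate
8 | tert-butyl (1R,6S)-6-hydroxy-3,5,5-trimethyl-4-(trifluoromethylsulfonyloxy)cyclohex-3-ene-1-carboxylate | CC1=C(OS(=O)(=O)C(F)(F)F)C(C)(C)[C@@H](O)[C@H](C(=O)OC(C)(C)C)C1 | intermediate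
9 | tert-butyl (1R,6S)-3,5,5-trimethyl-6-(triethylsilyloxy)-4-(trifluoromethylsulfonyloxy)cyclohex-3-ene-1-carboxylate | CC1=C(OS(=O)(=O)C(F)(F)F)C(C)(C)[C@@H](O[Si](CC)(CC)CC)[C@H](C(=O)OC(C)(C)C)C1 | intermediate
10 | tert-butyl (1R,6S)-3,5,5-trimethyl-6-(triethylsilyloxy)-4-(trimethylstannyl)cyclohex-3-ene-1-carboxylate | CC1=C([Sn](C)(C)C)C(C)(C)[C@@H](O[Si](CC)(CC)CC)[C@H](C(=O)OC(C)(C)C)C1 | intermediate
11 | alkenyllithium from 10 (Li in place of SnMe3) | [Li]C1=C(C)C[C@@H](C(=O)OC(C)(C)C)[C@H](O[Si](CC)(CC)CC)C1(C)C | intermediate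
12 | lithium alkoxide of the 1,2-adduct of 11 to C-2 of 3 (both C-4 epimers) | CC1=C(OC)C([O-])(C1=O)C1=C(C)C[C@@H](C(=O)OC(C)(C)C)[C@H](O[Si](CC)(CC)CC)C1(C)C.[Li+] | intermediate
13 | 4-[(4R,5S)-4-(tert-butoxycarbonyl)-2,6,6-trimethyl-5-(triethylsilyloxy)cyclohex-1-en-1-yl]-3-methoxy-4-(methoxymethoxy)-2-methylcyclobut-2-en-1-one (both C-4 epimers) | CC1=C(OC)C(OCOC)(C1=O)C1=C(C)C[C@@H](C(=O)OC(C)(C)C)[C@H](O[Si](CC)(CC)CC)C1(C)C | intermediate
14 | (Z)-dienylketene from ring opening of 13 (cyclohexenyl cis to the ketene-bearing carbon) | O=C=C(C)/C(OC)=C(OCOC)\C1=C(C)C[C@@H](C(=O)OC(C)(C)C)[C@H](O[Si](CC)(CC)CC)C1(C)C | intermediate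
15 | tert-butyl (6S,7R,8aS)-3-methoxy-4-(methoxymethoxy)-2,5,5,8a-tetramethyl-1-oxo-6-(triethylsilyloxy)-1,5,6,7,8,8a-hexahydronaphthalene-7-carboxylate | O=C1C(C)=C(OC)C(OCOC)=C2C(C)(C)[C@@H](O[Si](CC)(CC)CC)[C@H](C(=O)OC(C)(C)C)C[C@]12C | intermediate
16 | tert-butyl (6S,7R,8aS)-6-hydroxy-3-methoxy-4-(methoxymethoxy)-2,5,5,8a-tetramethyl-1-oxo-1,5,6,7,8,8a-hexahydronaphthalene-7-carboxylate | O=C1C(C)=C(OC)C(OCOC)=C2C(C)(C)[C@@H](O)[C@H](C(=O)OC(C)(C)C)C[C@]12C | intermediate
17 | tert-butyl (8aS)-3-methoxy-4-(methoxymethoxy)-2,5,5,8a-tetramethyl-1,6-dioxo-1,5,6,7,8,8a-hexahydronaphthalene-7-carboxylate (C-7 epimers and enol) | O=C1C(C)=C(OC)C(OCOC)=C2C(C)(C)C(=O)C(C(=O)OC(C)(C)C)C[C@]12C | intermediate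
18 | geraniol ((2E)-3,7-dimethylocta-2,6-dien-1-ol) | CC(C)=CCC/C(C)=C/CO | starting material
19 | (2S,3S)-2,3-epoxygeraniol | OC[C@@H]1O[C@@]1(C)CCC=C(C)C | intermediate
20 | (2S,3S,6R)-2,3:6,7-diepoxy-3,7-dimethyloctan-1-ol | OC[C@@H]1O[C@@]1(C)CC[C@H]1OC1(C)C | intermediate
21 | (2R,3S,6R)-2,3:6,7-diepoxy-1-iodo-3,7-dimethyloctane | IC[C@@H]1O[C@@]1(C)CC[C@H]1OC1(C)C | intermediate
22 | methyl acetoacetate | CC(=O)CC(=O)OC | starting material
23 | methyl (6S,7S,10R)-6,7:10,11-diepoxy-7,11-dimethyl-3-oxododecanoate | COC(=O)CC(=O)CC[C@@H]1O[C@@]1(C)CC[C@H]1OC1(C)C | intermediate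
24 | methyl (3R,5aS,9aS)-3-hydroxy-2,2,5a-trimethyl-7-oxodecahydro-1-benzoxepine-6-carboxylate (trans-fused; C-6 epimers and enol) | COC(=O)C1C(=O)CC[C@@H]2OC(C)(C)[C@H](O)CC[C@]21C | intermediate
25 | methyl (3R,5aS,9aS)-3-hydroxy-6-(2-methoxy-2-oxoethyl)-2,2,5a-trimethyl-7-oxodecahydro-1-benzoxepine-6-carboxylate (C-6 epimers) | COC(=O)CC1(C(=O)OC)C(=O)CC[C@@H]2OC(C)(C)[C@H](O)CC[C@]21C | intermediate
26 | methyl 2-[(3R,5aS,6S,9aS)-3-hydroxy-2,2,5a-trimethyl-7-oxodecahydro-1-benzoxepin-6-yl]acetate | COC(=O)C[C@@H]1C(=O)CC[C@@H]2OC(C)(C)[C@H](O)CC[C@]21C | intermediate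
27 | methyl 2-[(3R,5aS,9aS)-3-hydroxy-2,2,5a-trimethyl-7-methylidenedecahydro-1-benzoxepin-6-yl]acetate (C-6 side chain equatorial, cis to 5a-methyl) | COC(=O)C[C@@H]1C(=C)CC[C@@H]2OC(C)(C)[C@H](O)CC[C@]21C | intermediate
28 | methyl 2-[(3R,5aS,6R,7R,9aS)-3-hydroxy-2,2,5a,7-tetramethyldecahydro-1-benzoxepin-6-yl]acetate | COC(=O)C[C@@H]1[C@H](C)CC[C@@H]2OC(C)(C)[C@H](O)CC[C@]21C | intermediate
29 | methyl 2-[(5aS,6R,7R,9aS)-2,2,5a,7-tetramethyl-3-oxodecahydro-1-benzoxepin-6-yl]acetate | COC(=O)C[C@@H]1[C@H](C)CC[C@@H]2OC(C)(C)C(=O)CC[C@]21C | intermediate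
30 | methyl 2-[(5aS,6R,7R,9aS)-3,3-(ethylenedioxy)-2,2,5a,7-tetramethyldecahydro-1-benzoxepin-6-yl]acetate (1,3-dioxolane ketal of 29) | COC(=O)C[C@@H]1[C@H](C)CC[C@@H]2OC(C)(C)C3(OCCO3)CC[C@]21C | intermediate
31 | 2-[(5aS,6R,7R,9aS)-3,3-(ethylenedioxy)-2,2,5a,7-tetramethyldecahydro-1-benzoxepin-6-yl]ethanol | OCC[C@@H]1[C@H](C)CC[C@@H]2OC(C)(C)C3(OCCO3)CC[C@]21C | intermediate
32 | (5aS,6R,7R,9aS)-3,3-(ethylenedioxy)-6-(2-iodoethyl)-2,2,5a,7-tetramethyldecahydro-1-benzoxepine | ICC[C@@H]1[C@H](C)CC[C@@H]2OC(C)(C)C3(OCCO3)CC[C@]21C | intermediate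
33 | alkyllithium from 32 (Li in place of I) | [Li]CC[C@@H]1[C@H](C)CC[C@@H]2OC(C)(C)C3(OCCO3)CC[C@]21C | intermediate
34 | sodium enolate of the β-keto ester of 17 | O=C1C(C)=C(OC)C(OCOC)=C2C(C)(C)C([O-])=C(C(=O)OC(C)(C)C)C[C@]12C.[Na+] | intermediate
35 | C-1 tertiary carbinol from 1,2-addition of 33 to 34 (formed as its lithium alkoxide; C-1 epimers) | OC1(CC[C@@H]3[C@H](C)CC[C@@H]4OC(C)(C)C5(OCCO5)CC[C@]43C)C(C)=C(OC)C(OCOC)=C2C(C)(C)C(=O)C(C(=O)OC(C)(C)C)C[C@]12C | intermediate
36 | tert-butyl (8aR)-1-{2-[(5aS,6R,7R,9aS)-3,3-(ethylenedioxy)-2,2,5a,7-tetramethyldecahydro-1-benzoxepin-6-yl]ethyl}-4-(methoxymethoxy)-2,5,5,8a-tetramethyl-3,6-dioxo-3,5,6,7,8,8a-hexahydronaphthalene-7-carboxylate (C-7 epimers and enol) | CC1=C(CC[C@@H]2[C@H](C)CC[C@@H]3OC(C)(C)C4(OCCO4)CC[C@]32C)[C@@]2(C)CC(C(=O)OC(C)(C)C)C(=O)C(C)(C)C2=C(OCOC)C1=O | intermediate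
37 | sodwanone B | CC1=C(CC[C@@H]2[C@H](C)CC[C@@H]3OC(C)(C)C(=O)CC[C@]32C)[C@@]2(C)CCC(=O)C(C)(C)C2=C(O)C1=O | target

Total step count: 26. Longest linear sequence: 15 steps (18 → 37, steps 12 to 26); the ring A/B branch (4 → 17) has 10 steps and the squarate branch 1.

**Steps most likely to fail**

Step 9. What may go wrong is loss of facial control in the 6π closure (closure through a ring A conformer with the ester axial, or through a boat), which would deliver the C-8a epimer alongside 15. The fallback replaces kinetic control by recycling. It sets out from 13 and comes back at 15. After thermolysis as before, the epimer tert-butyl (6S,7R,8aR)-3-methoxy-4-(methoxymethoxy)-2,5,5,8a-tetramethyl-1-oxo-6-(triethylsilyloxy)-1,5,6,7,8,8a-hexahydronaphthalene-7-carboxylate F1 is separated by chromatography and irradiated (365 nm, toluene, −40 °C → rt). Photochemical ring opening of the 6,6-disubstituted cyclohexa-2,4-dienone regenerates ketene 14, which recloses thermally to the 15/F1 mixture, so repeated cycles funnel the material into 15.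

Step 16. What may go wrong is diversion of the cascade, by attack of the enol oxygen instead of the enol carbon or by 6-exo opening of the terminal epoxide to a tetrahydropyran. The fallback builds the two rings one after the other with known reactions. It sets out from 19 and comes back at 24 (together with its C-3 epimer, both of which give 29 in step 21). Iodination of 19 (I2, PPh3, imidazole) gives (2R,3S)-2,3-epoxy-1-iodo-3,7-dimethyloct-6-ene F2, which alkylates the dianion of 22 to methyl (6S,7S)-6,7-epoxy-7,11-dimethyl-3-oxododec-10-enoate F3. SnCl4 (CH2Cl2, −78 °C) then effects the epoxy β-keto ester carbocyclization, with inversion at the tertiary epoxide carbon, to methyl (2S,3S)-3-hydroxy-2-methyl-2-(4-methylpent-3-en-1-yl)-6-oxocyclohexane-1-carboxylate F4. Epoxidation of the side-chain alkene with m-chloroperbenzoic acid gives methyl (2S,3S)-2-[2-(3,3-dimethyloxiran-2-yl)ethyl]-3-hydroxy-2-methyl-6-oxocyclohexane-1-carboxylate F5 (both oxirane epimers), and camphorsulfonic acid closes the oxepane by 7-endo attack of the hydroxyl group at the tertiary epoxide carbon.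

Step 25. What may go wrong is failure of 1,2-addition at the hindered C-1 carbonyl, with proton transfer from the C-2 methyl group or electron transfer taking over. The fallback moves the union in front of the ring expansion. It sets out from 13 and 33 and comes back at 36. Alkyllithium 33 is added to the strained ketone of cyclobutenone 13 (THF, −78 °C); on warming, the cyclobutenoxide opens and recloses (charge-accelerated 4π/6π sequence under the same ring A control) to the lithium salt of tert-butyl (6S,7R,8aS)-1-{2-[(5aS,6R,7R,9aS)-3,3-(ethylenedioxy)-2,2,5a,7-tetramethyldecahydro-1-benzoxepin-6-yl]ethyl}-1-hydroxy-3-methoxy-4-(methoxymethoxy)-2,5,5,8a-tetramethyl-6-(triethylsilyloxy)-1,5,6,7,8,8a-hexahydronaphthalene-7-carboxylate F6. Aqueous oxalic acid transposes it to tert-butyl (6S,7R,8aR)-1-{2-[(5aS,6R,7R,9aS)-3,3-(ethylenedioxy)-2,2,5a,7-tetramethyldecahydro-1-benzoxepin-6-yl]ethyl}-4-(methoxymethoxy)-2,5,5,8a-tetramethyl-3-oxo-6-(triethylsilyloxy)-3,5,6,7,8,8a-hexahydronaphthalene-7-carboxylate F7. HF·pyridine then frees the corresponding C-6 alcohol, tert-butyl (6S,7R,8aR)-1-{2-[(5aS,6R,7R,9aS)-3,3-(ethylenedioxy)-2,2,5a,7-tetramethyldecahydro-1-benzoxepin-6-yl]ethyl}-6-hydroxy-4-(methoxymethoxy)-2,5,5,8a-tetramethyl-3-oxo-3,5,6,7,8,8a-hexahydronaphthalene-7-carboxylate F8, and Dess–Martin oxidation gives 36.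

Further compounds
F1 | step 9 | tert-butyl (6S,7R,8aR)-3-methoxy-4-(methoxymethoxy)-2,5,5,8a-tetramethyl-1-oxo-6-(triethylsilyloxy)-1,5,6,7,8,8a-hexahydronaphthalene-7-carboxylate | O=C1C(C)=C(OC)C(OCOC)=C2C(C)(C)[C@@H](O[Si](CC)(CC)CC)[C@H](C(=O)OC(C)(C)C)C[C@@]12C
F2 | step 16 | (2R,3S)-2,3-epoxy-1-iodo-3,7-dimethyloct-6-ene | IC[C@@H]1O[C@@]1(C)CCC=C(C)C
F3 | step 16 | methyl (6S,7S)-6,7-epoxy-7,11-dimethyl-3-oxododec-10-enoate | COC(=O)CC(=O)CC[C@@H]1O[C@@]1(C)CCC=C(C)C
F4 | step 16 | methyl (2S,3S)-3-hydroxy-2-methyl-2-(4-methylpent-3-en-1-yl)-6-oxocyclohexane-1-carboxylate | COC(=O)C1C(=O)CC[C@H](O)[C@@]1(C)CCC=C(C)C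
F5 | step 16 | methyl (2S,3S)-2-[2-(3,3-dimethyloxiran-2-yl)ethyl]-3-hydroxy-2-methyl-6-oxocyclohexane-1-carboxylate | COC(=O)C1C(=O)CC[C@H](O)[C@@]1(C)CCC1OC1(C)C
F6 | step 25 | tert-butyl (6S,7R,8aS)-1-{2-[(5aS,6R,7R,9aS)-3,3-(ethylenedioxy)-2,2,5a,7-tetramethyldecahydro-1-benzoxepin-6-yl]ethyl}-1-hydroxy-3-methoxy-4-(methoxymethoxy)-2,5,5,8a-tetramethyl-6-(triethylsilyloxy)-1,5,6,7,8,8a-hexahydronaphthalene-7-carboxylate | OC1(CC[C@@H]3[C@H](C)CC[C@@H]4OC(C)(C)C5(OCCO5)CC[C@]43C)C(C)=C(OC)C(OCOC)=C2C(C)(C)[C@@H](O[Si](CC)(CC)CC)[C@H](C(=O)OC(C)(C)C)C[C@]12C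
F7 | step 25 | tert-butyl (6S,7R,8aR)-1-{2-[(5aS,6R,7R,9aS)-3,3-(ethylenedioxy)-2,2,5a,7-tetramethyldecahydro-1-benzoxepin-6-yl]ethyl}-4-(methoxymethoxy)-2,5,5,8a-tetramethyl-3-oxo-6-(triethylsilyloxy)-3,5,6,7,8,8a-hexahydronaphthalene-7-carboxylate | CC1=C(CC[C@@H]2[C@H](C)CC[C@@H]3OC(C)(C)C4(OCCO4)CC[C@]32C)[C@@]2(C)C[C@@H](C(=O)OC(C)(C)C)[C@H](O[Si](CC)(CC)CC)C(C)(C)C2=C(OCOC)C1=O
F8 | step 25 | tert-butyl (6S,7R,8aR)-1-{2-[(5aS,6R,7R,9aS)-3,3-(ethylenedioxy)-2,2,5a,7-tetramethyldecahydro-1-benzoxepin-6-yl]ethyl}-6-hydroxy-4-(methoxymethoxy)-2,5,5,8a-tetramethyl-3-oxo-3,5,6,7,8,8a-hexahydronaphthalene-7-carboxylate | CC1=C(CC[C@@H]2[C@H](C)CC[C@@H]3OC(C)(C)C4(OCCO4)CC[C@]32C)[C@@]2(C)C[C@@H](C(=O)OC(C)(C)C)[C@H](O)C(C)(C)C2=C(OCOC)C1=O
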